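## The problem

Compound 16 is a benzophenone whose carbonyl carbon C7 joins two highly oxygenated rings. Each ring carries two substituents ortho to C7 (OH and OCH3 on ring A, OCH3 and CH3 on ring B), so the C1–C7–C1' unit is tetra-ortho-substituted and any bond made at C7 must tolerate crowding. The target has no stereocentre; the only one that can arise on the way is a carbinol at C7, which controls nothing and must be erased by oxidation. The real difficulty is positional. Ring A bears five different substituents (C1 acyl, C2 OH, C3 Cl, C4 OCH3, C6 OCH3), and chlorine must sit at C3 between hydroxyl and methoxy, not at the electronically similar C5. Ring B must carry CH3 at C6', OCH3 at C2' and the free hydroxyl at C4'. Two phenols must emerge free beside three methyl ethers, so each needs a temporary group that is removed without touching OCH3. The Lewis acids that drive a Friedel–Crafts acylation (AlCl3, BCl3) cleave exactly the methyl ethers ortho to the carbonyl, and the aryl chloride rules out hydrogenolysis. The enabling feature is the contiguous C6' (CH3), C1' (acyl), C2' (OCH3) edge of ring B with oxygen at C4' para to the acyl carbon. This is the pattern left when a 3-methoxybenzyne takes a carbon nucleophile at the aryne carbon remote from methoxy and an electrophile at the carbon next to it. Ring B can therefore be written onto a 1,3,5-trisubstituted fluoroarene that has no carbon substituent. On ring A, C1 and C3 both flank the C2 oxygen, so one directing group on that oxygen can place both the chlorine and the formyl carbon.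

## Retrosynthesis

**Protecting groups (16 ⇐ 15 ⇐ 14).** The O–CH2OCH3 bond at C2 and the O–Si bond at C4' are cut. The ring A hydroxyl is carried as a methoxymethyl ether because that group also serves as the lithiation director when ring A is built. The ring B hydroxyl is carried as a triisopropylsilyl ether because the key step needs a bulky, non-directing, base-stable group there. Fluoride removes silicon (14 → 15) and methanolic acid removes the acetal (15 → 16); neither touches the three methyl ethers or the chloride.

**Oxidation level at C7 (14 ⇐ 13).** The ketone 14 is traced to the racemic carbinol 13. Addition of an aryllithium to an aldehyde tolerates two ortho substituents on each partner far better than any acyl transfer, so one extra oxidation step is accepted.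

**Key disconnection (13 ⇐ 2 + 9 + 8).** Two bonds of ring B are cut at once: C1'–C7 and C6'–CH3. The neighbouring cut at C1–C7 (ring A nucleophile, ring B aldehyde) would require a ready-made, fully substituted ring B. A Friedel–Crafts cut at C7 would face ambiguous regiochemistry and ether cleavage. The chosen cut instead reduces ring B to the silyl ether 2, which has only F, OCH3 and OSi(iPr)3 in a 1,3,5 arrangement, plus methyllithium 9 and the ring A aldehyde 8. The forward reaction must do four things in one flask:
- lithiate 2 only between F and OCH3, giving 10;
- release the aryne 11 by loss of LiF;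
- add 9 at the former C–F carbon, giving 12;
- add 12 to the formyl group of 8.

**Ring B precursor (2 ⇐ 1).** Cutting the O–Si bond leads to commercial 3-fluoro-5-methoxyphenol 1. Silylation is needed only to mask the acidic OH and to shield the two ring positions next to it.

**Ring A aldehyde (8 ⇐ 6 ⇐ 4 ⇐ 3).** The C1–CHO bond and then the C3–Cl bond are cut, each as the product of an ortho-lithiation directed by the methoxymethyl ether (aryllithiums 7 and 5). That ether outranks methoxy as a director, so the two electrophiles go one after the other to the two positions flanking the C2 oxygen, which is the ring A pattern of 16. Electrophilic chlorination of a phloroglucinol ether would not distinguish C3 from C5. The sequence ends at 1,3-dimethoxy-5-(methoxymethoxy)benzene 4 and commercial 3,5-dimethoxyphenol 3.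

## Roads not taken

**Alternative 1:** Ring B is cut at C1'–C6' and C2'–C3' and built from acyclic carbon. The ring A β-keto ester methyl 3-[3-chloro-4,6-dimethoxy-2-(methoxymethoxy)phenyl]-3-oxopropanoate A1 would react with (E)-pent-3-en-2-one A2 under NaOMe. Michael addition forms C1'–C6', and Claisen attack of the methyl ketone enolate on the ester closes the ring to the dione A3.
- Merits: C7 is a ketone from the start, the methyl position is fixed by A2, and no organolithium or cryogenic step is needed for ring B.
- Weak points: A3 is a cyclohexanedione and must be dehydrogenated in the presence of an electron-rich ring A and an acetal. After aromatisation both ring B oxygens are free hydroxyls, and the one that must become the methyl ether (C2') is chelated to the ketone and is the less nucleophilic. Protection at C4', methylation at C2' and deprotection would follow. A1 also costs extra steps beyond an aldehyde of the type of 8.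
- Comparison: its key step is ordinary enolate chemistry and avoids the competition for the aryne, which is a real advantage. The chosen plan sets against this that 13 already has ring B aromatic with its two oxygens differentiated, so three routine steps finish the synthesis where this road needs at least five.

**Alternative 2:** Ring A is cut at C1–C2 and traced to a folded polyketide chain. The pyrone 4-hydroxy-6-{2-[2-methoxy-4-(methoxymethoxy)-6-methylphenyl]-2-oxoethyl}-2H-pyran-2-one A4 would be opened by Mg(OMe)2 in methanol to the chelated triketo ester A5. The methylene next to the aryl ketone would then attack the ester carbonyl (Claisen) to give the trihydroxybenzophenone A6.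
- Merits: the route is biomimetic, the 2,4,6-oxygen pattern of ring A arises by itself, C7 is at the ketone level, and ring A needs no protecting group.
- Weak points: A6 has no chlorine. After two O-methylations (feasible, since the chelated hydroxyl reacts last), an electrophilic chlorination must choose C3 over C5 and must spare ring B, with nothing to direct it. The aldol mode of cyclisation of A5 competes. A4 has to be assembled from a fully substituted ring B acyl unit, so the 1,2,3-pattern of ring B must still be bought or made elsewhere.
- Comparison: this road is more elegant in how ring A arises. The chosen plan places chlorine by directed lithiation before the rings are joined and makes the ring B pattern in the coupling itself.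

**Alternative 3:** Both bonds to C7 are cut, with carbon monoxide A8 as a one-carbon linchpin. A zerovalent palladium catalyst such as Pd(PPh3)4 would insert into the C–I bond of 2-chloro-4-iodo-1,5-dimethoxy-3-(methoxymethoxy)benzene A7. A8 would insert to give an acyl complex of divalent palladium, and [2-methoxy-4-(methoxymethoxy)-6-methylphenyl]boronic acid A9 would transmetalate. Reductive elimination would give the ketone A10.
- Merits: the ketone forms directly, and both phenols carry the same acetal, so one acid step finishes the synthesis. A7 would come from 6 by the lithiation of step 4 with an iodine quench. In steps after the coupling (one against three) and in longest linear sequence this road is better than the chosen one.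
- Weak points: both partners are di-ortho-substituted and electron-rich. Transmetalation to a hindered acylpalladium is slow, the 2,6-disubstituted boronic acid A9 is prone to protodeboronation, and direct biaryl coupling without A8 competes. A9 also presupposes a ring B halide with the methyl in place, and its regioselective preparation from an orcinol ether is not secured.
- Comparison: the chosen plan accepts two more steps. In return its coupling event (aryllithium plus aldehyde) is a reaction type known to tolerate this degree of ortho substitution, and the methyl-bearing ring B pattern is made in the same operation.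

Key step: step 5

Assumption: the carbinol carbon of 13 is left uncontrolled (racemic), because it becomes the carbonyl carbon of 16, which has no stereocentre; 1, 3 and 9 are taken as purchased.

## Route

Step 1
Reactants: 1 3-fluoro-5-methoxyphenol
Product: 2 (3-fluoro-5-methoxyphenoxy)tri(propan-2-yl)silane
Conditions: iPr3SiCl, imidazole, DMF, rt
Reagents that add atoms: chlorotri(propan-2-yl)silane (iPr3SiCl), CC(C)[Si](Cl)(C(C)C)C(C)C
Why: O-silylation of a phenol with a silyl chloride and imidazole. The triisopropylsilyl ether withstands alkyllithiums, does not direct lithiation and is bulky enough to shield its two neighbouring ring positions and to resist silyl migration to carbon.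

Step 2
Reactants: 3 3,5-dimethoxyphenol
Product: 4 1,3-dimethoxy-5-(methoxymethoxy)benzene
Conditions: MOMCl, iPr2NEt, CH2Cl2, 0 °C → rt
Reagents that add atoms: chloromethyl methyl ether (MOMCl), COCCl
Why: O-alkylation of a phenol to its methoxymethyl ether under amine base. The acetal masks the phenol and is the directing group for both lithiations that follow.

Step 3
Reactants: 4 1,3-dimethoxy-5-(methoxymethoxy)benzene
Product: 6 2-chloro-1,5-dimethoxy-3-(methoxymethoxy)benzene, via aryllithium 5 (not isolated)
Conditions: nBuLi, TMEDA, THF, 0 °C; C2Cl6, −78 °C → rt
Reagents that add atoms: hexachloroethane (C2Cl6), ClC(Cl)(Cl)C(Cl)(Cl)Cl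
Why: Directed ortho-metalation. The chelating methoxymethyl ether outranks methoxy, so lithium enters one of the two equivalent positions between OCH2OCH3 and OCH3 rather than between the two methoxy groups. Hexachloroethane then transfers chlorine to the aryllithium with loss of tetrachloroethene and LiCl.

Step 4
Reactants: 6 2-chloro-1,5-dimethoxy-3-(methoxymethoxy)benzene
Product: 8 3-chloro-4,6-dimethoxy-2-(methoxymethoxy)benzaldehyde, via aryllithium 7 (not isolated)
Conditions: nBuLi, TMEDA, THF, −78 → −20 °C; DMF, −78 °C → rt; H2O
Reagents that add atoms: N,N-dimethylformamide (DMF), CN(C)C=O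
Why: Second directed ortho-metalation followed by formylation with DMF. The only position still flanking the methoxymethyl ether is lithiated in preference to the one between the two methoxy groups. The chloride has no ortho hydrogen and does not exchange with nBuLi at low temperature.

Step 5
Reactants: 2 (3-fluoro-5-methoxyphenoxy)tri(propan-2-yl)silane, 9 methyllithium, 8 3-chloro-4,6-dimethoxy-2-(methoxymethoxy)benzaldehyde
Product: 13 rac-[3-chloro-4,6-dimethoxy-2-(methoxymethoxy)phenyl]{2-methoxy-6-methyl-4-[tri(propan-2-yl)silyloxy]phenyl}methanol, via fluoroaryllithium 10 (not isolated), via aryne 11 (not isolated), via methylated aryllithium 12 (not isolated)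
Conditions: sBuLi (1.0 equiv), THF, −78 °C; MeLi (2 equiv), −78 → −30 °C; 8 (2.2 equiv), −78 → 0 °C; H2O
Reagents that add atoms: none
Why: sBuLi removes the proton of 2 that lies between F and OCH3 (directed ortho-metalation; both groups acidify this site, while the two positions flanking the bulky, non-coordinating silyl ether are shielded) and gives 10, which persists at −78 °C. On warming, 10 loses LiF and the aryne 11 forms across exactly these two carbons. Methyllithium 9 adds to the aryne carbon that carried fluorine, remote from OCH3, because this puts the carbanion next to the inductively withdrawing, lithium-coordinating methoxy group, as is usual for 3-alkoxybenzynes; this makes the C6'–CH3 bond and gives 12. After recooling, 12 attacks the formyl group of 8 and makes the C1'–C7 bond, and aqueous quench gives 13. The closest known reaction type is ortho-lithiation of a 3-fluoroanisole, loss of LiF, addition of an organolithium to the 3-methoxybenzyne and electrophilic trapping of the resulting 2-lithioanisole. No ring is closed. The carbinol carbon is the only new stereocentre; nothing controls it, 13 should form as the racemate, and the centre is removed in step 6. The step needs site-selective lithiation (secured by the F/OCH3 pair and the silyl bulk), regioselective carbolithiation (secured by the methoxy group beside the triple bond) and capture of 11 by 9 ahead of 10 (favoured by having 9 present in excess before the aryne is released).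

Step 6
Reactants: 13 rac-[3-chloro-4,6-dimethoxy-2-(methoxymethoxy)phenyl]{2-methoxy-6-methyl-4-[tri(propan-2-yl)silyloxy]phenyl}methanol
Product: 14 [3-chloro-4,6-dimethoxy-2-(methoxymethoxy)phenyl]{2-methoxy-6-methyl-4-[tri(propan-2-yl)silyloxy]phenyl}methanone
Conditions: Dess–Martin periodinane, pyridine, CH2Cl2, 0 °C → rt
Reagents that add atoms: none
Why: Dess–Martin oxidation of a secondary diaryl carbinol to the ketone under nearly neutral, buffered conditions that spare the acetal, the silyl ether and the electron-rich rings. The stereocentre of 13 disappears here.

Step 7
Reactants: 14 [3-chloro-4,6-dimethoxy-2-(methoxymethoxy)phenyl]{2-methoxy-6-methyl-4-[tri(propan-2-yl)silyloxy]phenyl}methanone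
Product: 15 [3-chloro-4,6-dimethoxy-2-(methoxymethoxy)phenyl](4-hydroxy-2-methoxy-6-methylphenyl)methanone
Conditions: Bu4NF, THF, 0 °C; H2O
Reagents that add atoms: none
Why: Fluoride-induced cleavage of an aryl silyl ether. The phenoxide para to the ketone is a good leaving group from silicon, and the acetal, methyl ethers and chloride are inert to fluoride.

Step 8
Reactants: 15 [3-chloro-4,6-dimethoxy-2-(methoxymethoxy)phenyl](4-hydroxy-2-methoxy-6-methylphenyl)methanone
Product: 16 (3-chloro-2-hydroxy-4,6-dimethoxyphenyl)(4-hydroxy-2-methoxy-6-methylphenyl)methanone
Conditions: HCl, MeOH, 40 °C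
Reagents that add atoms: none
Why: Acid-catalysed acetal exchange removes the methoxymethyl group as dimethoxymethane. The freed C2 hydroxyl is stabilised by its hydrogen bond to the ketone, and the aryl methyl ethers are stable to Brønsted acid in methanol.

## Compound list

1 | 3-fluoro-5-methoxyphenol | COc1cc(O)cc(F)c1 | starting material
2 | (3-fluoro-5-methoxyphenoxy)tri(propan-2-yl)silane | COc1cc(F)cc(O[Si](C(C)C)(C(C)C)C(C)C)c1 | intermediate
3 | 3,5-dimethoxyphenol | COc1cc(O)cc(OC)c1 | starting material
4 | 1,3-dimethoxy-5-(methoxymethoxy)benzene | COCOc1cc(OC)cc(OC)c1 | intermediate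
5 | [2,4-dimethoxy-6-(methoxymethoxy)phenyl]lithium | [Li]c1c(OC)cc(OC)cc1OCOC | intermediate
6 | 2-chloro-1,5-dimethoxy-3-(methoxymethoxy)benzene | COCOc1cc(OC)cc(OC)c1Cl | intermediate
7 | [3-chloro-4,6-dimethoxy-2-(methoxymethoxy)phenyl]lithium | [Li]c1c(OC)cc(OC)c(Cl)c1OCOC | intermediate
8 | 3-chloro-4,6-dimethoxy-2-(methoxymethoxy)benzaldehyde | COCOc1c(Cl)c(OC)cc(OC)c1C=O | intermediate
9 | methyllithium | [Li]C | starting material
10 | {2-fluoro-6-methoxy-4-[tri(propan-2-yl)silyloxy]phenyl}lithium | [Li]c1c(F)cc(O[Si](C(C)C)(C(C)C)C(C)C)cc1OC | intermediate
11 | 3-methoxy-5-[tri(propan-2-yl)silyloxy]benzyne (1,2-didehydro-3-methoxy-5-[tri(propan-2-yl)silyloxy]benzene) | COC1=CC(O[Si](C(C)C)(C(C)C)C(C)C)=CC#C1 | intermediate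
12 | {2-methoxy-6-methyl-4-[tri(propan-2-yl)silyloxy]phenyl}lithium | [Li]c1c(C)cc(O[Si](C(C)C)(C(C)C)C(C)C)cc1OC | intermediate
13 | rac-[3-chloro-4,6-dimethoxy-2-(methoxymethoxy)phenyl]{2-methoxy-6-methyl-4-[tri(propan-2-yl)silyloxy]phenyl}methanol | COCOc1c(Cl)c(OC)cc(OC)c1C(O)c1c(C)cc(O[Si](C(C)C)(C(C)C)C(C)C)cc1OC | intermediate
14 | [3-chloro-4,6-dimethoxy-2-(methoxymethoxy)phenyl]{2-methoxy-6-methyl-4-[tri(propan-2-yl)silyloxy]phenyl}methanone | COCOc1c(Cl)c(OC)cc(OC)c1C(=O)c1c(C)cc(O[Si](C(C)C)(C(C)C)C(C)C)cc1OC | intermediate
15 | [3-chloro-4,6-dimethoxy-2-(methoxymethoxy)phenyl](4-hydroxy-2-methoxy-6-methylphenyl)methanone | COCOc1c(Cl)c(OC)cc(OC)c1C(=O)c1c(C)cc(O)cc1OC | intermediate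
16 | (3-chloro-2-hydroxy-4,6-dimethoxyphenyl)(4-hydroxy-2-methoxy-6-methylphenyl)methanone | COc1cc(OC)c(C(=O)c2c(C)cc(O)cc2OC)c(O)c1Cl | target

## Step count and risks

Total: 8 steps. Longest linear sequence: 7 steps (3 → 4 → 6 → 8 → 13 → 14 → 15 → 16); the ring B branch (1 → 2) joins at step 5.

**Step 5 (key step).** Three things can go wrong.
- Capture of the aryne 11 by the aryllithium 10 still present, or by residual sBuLi, instead of by the aggregated and less nucleophilic methyllithium 9. This would lead to self-coupling or sec-butyl incorporation.
- Incomplete site selectivity in the lithiation of 2, which would move the aryne to the other side of fluorine.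
- Consumption of 8 by the surplus of 9. This forces an excess of the aldehyde and a chromatographic separation, and the addition of the di-ortho-substituted 12 to the di-ortho-substituted 8 may be slow.

Fallback, setting out from 6 and rejoining at 13: the polarity of the C7 bond construction is reversed and the aryne is given up. Commercial 2,4-dihydroxy-6-methylbenzaldehyde F1 would be silylated at its non-chelated C4 hydroxyl (iPr3SiCl, imidazole) to 2-hydroxy-6-methyl-4-[tri(propan-2-yl)silyloxy]benzaldehyde F2. The chelated hydroxyl would be methylated (MeI, Ag2O) to 2-methoxy-6-methyl-4-[tri(propan-2-yl)silyloxy]benzaldehyde F3. The ring A aryllithium 7, generated from 6 exactly as in step 4, would then be added to F3 to give 13.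

**Step 4.** The risk is loss of regiocontrol in the second lithiation. The methoxymethyl ether is now flanked by chlorine and may coordinate less well, so deprotonation between the two methoxy groups could compete; attack of nBuLi at the chloride is also possible. The same detour would also cover a regiochemical problem in step 3. Fallback, setting out from 3 and rejoining at 8: both lithiations are replaced by phenol-directed electrophilic chemistry. Amine-catalysed ortho-chlorination of 3 with SO2Cl2 would give 2-chloro-3,5-dimethoxyphenol F4, from which the para isomer would have to be separated. Magnesium phenoxide-directed ortho-formylation (MgCl2, Et3N, paraformaldehyde; Casnati–Skattebøl conditions) at the only free ortho position would give 3-chloro-2-hydroxy-4,6-dimethoxybenzaldehyde F5. MOMCl with iPr2NEt would then give 8.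

**Step 6.** The oxidation may be sluggish because the carbinol is flanked by four ortho substituents. The doubly benzylic, electron-rich carbinol may also ionise under the acetic acid released, with loss of the acetal or self-condensation. Fallback, setting out from 6 and rejoining at 14: the oxidation is avoided by raising the oxidation level of the electrophile. Aryllithium 7 would be quenched with N-methoxy-N-methylcarbamoyl chloride to give the Weinreb amide 3-chloro-N,4,6-trimethoxy-N-methyl-2-(methoxymethoxy)benzamide F6, which would replace 8 in step 5. Addition of 12 would give a chelated tetrahedral adduct that should survive the surplus methyllithium and release 14 on aqueous work-up.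

**Step 8.** The methoxymethyl cation set free under acid may be captured by the electron-rich rings, above all by ring B once its phenol is free. This would give hydroxymethylated or methylene-bridged by-products. Fallback, setting out from 14 and rejoining at 16: the order of the deprotections is reversed, so that the acetal is cleaved while ring B is still silylated and shielded. HCl in methanol on 14 would give (3-chloro-2-hydroxy-4,6-dimethoxyphenyl){2-methoxy-6-methyl-4-[tri(propan-2-yl)silyloxy]phenyl}methanone F7, and Bu4NF would then give 16.

## Further compounds

F1 | step 5 | 2,4-dihydroxy-6-methylbenzaldehyde (purchased) | Cc1cc(O)cc(O)c1C=O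
F2 | step 5 | 2-hydroxy-6-methyl-4-[tri(propan-2-yl)silyloxy]benzaldehyde | Cc1cc(O[Si](C(C)C)(C(C)C)C(C)C)cc(O)c1C=O
F3 | step 5 | 2-methoxy-6-methyl-4-[tri(propan-2-yl)silyloxy]benzaldehyde | COc1cc(O[Si](C(C)C)(C(C)C)C(C)C)cc(C)c1C=O
F4 | step 4 | 2-chloro-3,5-dimethoxyphenol | COc1cc(O)c(Cl)c(OC)c1
F5 | step 4 | 3-chloro-2-hydroxy-4,6-dimethoxybenzaldehyde | COc1cc(OC)c(C=O)c(O)c1Cl
F6 | step 6 | 3-chloro-N,4,6-trimethoxy-N-methyl-2-(methoxymethoxy)benzamide | COCOc1c(Cl)c(OC)cc(OC)c1C(=O)N(C)OC
F7 | step 8 | (3-chloro-2-hydroxy-4,6-dimethoxyphenyl){2-methoxy-6-methyl-4-[tri(propan-2-yl)silyloxy]phenyl}methanone | COc1cc(OC)c(C(=O)c2c(C)cc(O[Si](C(C)C)(C(C)C)C(C)C)cc2OC)c(O)c1Cl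
A1 | alternative 1 | methyl 3-[3-chloro-4,6-dimethoxy-2-(methoxymethoxy)phenyl]-3-oxopropanoate | COC(=O)CC(=O)c1c(OC)cc(OC)c(Cl)c1OCOC
A2 | alternative 1 | (E)-pent-3-en-2-one | C/C=C/C(C)=O
A3 | alternative 1 | racemic trans-4-[3-chloro-4,6-dimethoxy-2-(methoxymethoxy)benzoyl]-5-methylcyclohexane-1,3-dione (one enantiomer drawn) | C[C@@H]1CC(=O)CC(=O)[C@H]1C(=O)c1c(OC)cc(OC)c(Cl)c1OCOC
A4 | alternative 2 | 4-hydroxy-6-{2-[2-methoxy-4-(methoxymethoxy)-6-methylphenyl]-2-oxoethyl}-2H-pyran-2-one | O=C1C=C(O)C=C(CC(=O)c2c(C)cc(OCOC)cc2OC)O1
A5 | alternative 2 | methyl 7-[2-methoxy-4-(methoxymethoxy)-6-methylphenyl]-3,5,7-trioxoheptanoate | COC(=O)CC(=O)CC(=O)CC(=O)c1c(C)cc(OCOC)cc1OC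
A6 | alternative 2 | [2-methoxy-4-(methoxymethoxy)-6-methylphenyl](2,4,6-trihydroxyphenyl)methanone | Oc1cc(O)c(C(=O)c2c(C)cc(OCOC)cc2OC)c(O)c1
A7 | alternative 3 | 2-chloro-4-iodo-1,5-dimethoxy-3-(methoxymethoxy)benzene | COCOc1c(Cl)c(OC)cc(OC)c1I
A8 | alternative 3 | carbon monoxide | [C-]#[O+]
A9 | alternative 3 | [2-methoxy-4-(methoxymethoxy)-6-methylphenyl]boronic acid | COCOc1cc(C)c(B(O)O)c(OC)c1
A10 | alternative 3 | [3-chloro-4,6-dimethoxy-2-(methoxymethoxy)phenyl][2-methoxy-4-(methoxymethoxy)-6-methylphenyl]methanone | COCOc1cc(C)c(C(=O)c2c(OC)cc(OC)c(Cl)c2OCOC)c(OC)c1
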